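**Assumption:** the target is achiral. C2 of 5, 6 and 7 is a racemic centre that is destroyed in step 4, and 5 is taken to equilibrate with its open-chain tautomer 4, both entering step 3 through the same C2 oxocarbenium ion.

## The problem

The target is a 2-aryloxychromone. Ring A is a phloroglucinol-derived benzo ring (5-OH, 7-O-prenyl), ring C is a 4-pyranone, and ring B is a hydroquinone unit bound to C2 through an exocyclic oxygen. There is no stereocentre, so the difficulty is connectivity and chemoselectivity. The hard bond system is C2–O–C1′: C2 is at the carboxylic acid oxidation level (bound to O1 and to the aryloxy oxygen, vinylogous to C4=O), and no simple three-carbon building block carries that pattern. The C2 aryloxy group is a leaving group: alkoxides and amines add at C2 and expel it, and aqueous acid hydrolyses the system to a 4-hydroxycoumarin. Three phenolic oxygens must end up different: O5 free and chelated to C4=O, O7 prenylated, O4′ free. The prenyl ether ionises in acid, undergoes Claisen rearrangement on heating, is reduced by H2 over palladium and is attacked by peroxides, so it must be installed after all such steps.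

The feature the plan exploits is the exocyclic oxygen between C2 of ring C and C1′ of ring B. Without it the skeleton is that of a 2-hydroxyflavanone, the most accessible C6–C3–C6 framework. Ring B carries a para oxygen (O4′), which makes it an excellent migrating group from carbon to electron-deficient oxygen. O1 stabilises a cation at C2, and the C3 hydrogens alpha to C4=O allow that cation to collapse to the pyranone.

## Retrosynthesis

**12 ⇒ 10 + 11.** The O7–CH2 bond of target 12 is cut to give the triol 10 (5,7-dihydroxy-2-(4-hydroxyphenoxy)chromen-4-one) and prenyl bromide 11. The prenyl group would not survive the peroxide, the acylating acid medium or the hydrogenolysis used earlier, so it must come last. The forward reaction must alkylate one of three phenols. O7–H is a vinylogous carboxylic acid (para to the C4a–C4=O unit), O5–H is locked in a hydrogen bond to C4=O, and O4′–H is an ordinary hydroquinone monoether phenol, so a hydrogencarbonate base should ionise only O7–H.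

**10 ⇒ 9.** The three O–benzyl bonds are cut, giving the tribenzyl ether 9. Benzyl is chosen because ring B needs a para alkoxy donor in the key step (an acyl group would lower its migratory aptitude, a free OH would be acylated). Benzyl ethers also survive amide base, H2O2 with acid and trifluoroacetic anhydride, and they come off under neutral hydrogenolysis, which the C2 aryloxy group tolerates.

**9 ⇒ 6 (key disconnection).** The exocyclic oxygen is taken out from between C2 and C1′: the C1′–O bond is cut and a C2–C1′ bond is drawn, leaving the oxygen on C2 as part of a hydroperoxide. The precursor is the 2-hydroperoxyflavanone 6. This is preferred over the neighbouring cut (C2–O, phenoxide plus a chromone with a C2 leaving group) because ring B is then delivered as a carbon substituent by ordinary carbonyl chemistry, with no leaving group to install and discard. It follows a plausible biogenesis, which is assumed here and not established: oxygen insertion into the C2–C1′ bond of a C2-oxygenated flavanone, the stage just before the co-occurring flavones. The forward reaction must make ring B, and not C3, migrate to oxygen, and the resulting C2 cation must lose the C3 proton and not be hydrolysed.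

**6 ⇒ 5.** The C2–OOH bond is traced to the C2–OH of the cyclic hemiketal 5 (a 2-hydroxyflavanone) by exchange with H2O2. The forward reaction needs mild acid so that the C2 oxocarbenium ion is captured by H2O2 faster than it loses a proton to give the flavone.

**5 ⇒ 4 ⇒ 2 + 3.** The hemiketal O1–C2 bond is opened to the β-diketone 4, and the C2–C3 bond is then cut by a Claisen-type disconnection into the acetophenone 2 and 4-(benzyloxy)benzoyl chloride 3. One C–C bond joins two simple aromatic building blocks and gives all fifteen skeletal carbons. The forward reaction must acylate the enolate carbon of 2, or reach the same product by 1,5-acyl shift from the phenol ester.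

**2 ⇒ 1.** Two O–benzyl bonds are cut to 2′,4′,6′-trihydroxyacetophenone 1. Compound 1 is symmetric, and the last ortho OH is chelated to the acetyl group, so dibenzylation stops at 2.

## Roads not taken

**Alternative 1:** The most obvious cut is the C2–O(aryl) bond by addition–elimination. The forward key step would treat 5,7-bis(benzyloxy)-2-(methylsulfonyl)-4H-chromen-4-one A1 with the phenoxide of 4-(benzyloxy)phenol A2 to give 9. A1 needs three steps from 2 (ring closure with a one-carbon sulfur electrophile, S-methylation, S-oxidation), all spent on a leaving group that is then discarded, so 2 → 9 takes four steps against three in the chosen plan. Addition at C2 is also slowed by the donor oxygens at C5 and C7. This chemistry is the more secure one, and it is kept as the fallback for the key step.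

**Alternative 2:** Ring C could be assembled in one operation by cutting O1–C2 and both bonds to C4. The forward key step would be a carbonylative Sonogashira coupling (zerovalent palladium, CO) of 3,5-bis(benzyloxy)-2-iodophenol A4 with the aryl ethynyl ether A3, followed by 6-endo-dig closure of the aryloxy ynone A5 to 9. A3 must be made at low temperature and is prone to hydration and polymerisation. In A5 the alkyne carbon bearing the aryloxy group is a strongly activated acceptor, so the amine base needed for the coupling would add there and expel aryloxide, and the phenol could also close 5-exo. A4 needs its own regioselective iodination. The chosen plan has a shorter run-up and no such sensitive intermediates.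

**Alternative 3:** The aryl–oxygen bond O–C1′ could be cut, with O-arylation of 5,7-bis(benzyloxy)-4-hydroxycoumarin A6 by the diaryliodonium salt A7 (or a copper-mediated coupling) as the forward key step. The anion of A6 is ambident, with its charge on O4 and C3, so aryl transfer should give the 4-aryloxycoumarin A8 or the 3-aryl compound A9. The wanted arylation at the lactone carbonyl oxygen would have to form the less stable 4-pyranone isomer, and the substrate offers nothing to enforce that. The chosen plan fixes the regiochemistry by construction, since the oxygen is inserted exactly into the C2–C1′ bond.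

Key step: step 4

## Route

Step 1
Reactants: 1 1-(2,4,6-trihydroxyphenyl)ethanone
Product: 2 1-[2,4-bis(benzyloxy)-6-hydroxyphenyl]ethanone
Conditions: BnBr (2.1 equiv), K2CO3 (2.2 equiv), DMF, 0 °C to rt
Reagents that add atoms: benzyl bromide, BrCc1ccccc1
Why: Williamson etherification; the para OH and one of the two equivalent ortho OH groups react, and the remaining ortho OH is hydrogen-bonded to the acetyl C=O and should resist alkylation, so the symmetric starting material should give one dibenzyl ether.

Step 2
Reactants: 2 1-[2,4-bis(benzyloxy)-6-hydroxyphenyl]ethanone; 3 4-(benzyloxy)benzoyl chloride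
Product: 5 5,7-bis(benzyloxy)-2-[4-(benzyloxy)phenyl]-2-hydroxychroman-4-one, via β-diketone 4 (not isolated)
Conditions: LiN(SiMe3)2 (3.3 equiv), THF, −78 to −10 °C; then 3, −78 °C to rt; cold 1 M HCl work-up
Reagents that add atoms: none
Why: Claisen-type C-acylation of the lithium phenoxide–enolate dianion of 2; any O-aroylated material should converge on the same diketone by Baker–Venkataraman 1,5-acyl shift under the excess base. On acidic work-up 4 should close 6-exo-trig to the racemic hemiketal 5, favoured because the C5 benzyloxy group twists the aryl ketone out of the chelated enol form.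

Step 3
Reactants: 5 5,7-bis(benzyloxy)-2-[4-(benzyloxy)phenyl]-2-hydroxychroman-4-one
Product: 6 5,7-bis(benzyloxy)-2-[4-(benzyloxy)phenyl]-2-hydroperoxychroman-4-one
Conditions: H2O2 (50% aq., 10 equiv), camphorsulfonic acid (0.1 equiv), THF, 0 °C; aqueous wash, dry, use cold in solution
Reagents that add atoms: hydrogen peroxide, OO
Why: Acid-catalysed hemiketal-to-perketal exchange through the C2 oxocarbenium ion, a known route from lactols and hemiketals to α-alkoxy hydroperoxides; H2O2 is the better nucleophile and the perketal the more stable adduct. The C4 ketone is a vinylogous carbonate carbonyl of the trioxygenated ring A and should not add peroxide.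

Step 4
Reactants: 6 5,7-bis(benzyloxy)-2-[4-(benzyloxy)phenyl]-2-hydroperoxychroman-4-one
Product: 9 5,7-bis(benzyloxy)-2-[4-(benzyloxy)phenoxy]-4H-chromen-4-one, via peroxy trifluoroacetate 7 (not isolated), via dioxocarbenium trifluoroacetate 8 (not isolated)
Conditions: (CF3CO)2O (1.2 equiv), 2,6-lutidine (2.5 equiv), 4 Å MS, CH2Cl2, −40 to 0 °C
Reagents that add atoms: none
Why: Proposed new method: Criegee rearrangement of a cyclic flavonoid perketal with carbon-to-oxygen shift of ring B; the hydroperoxide oxygen of 6 is trifluoroacetylated to 7, whose O–O bond ionises with concerted 1,2-migration of the 4-benzyloxyphenyl group from C2 to the proximal peroxide oxygen, pushed by a lone pair of O1 and passing through a phenonium-like transition state that the para oxygen stabilises. The result is the ring C dioxocarbenium ion 8 (C2 bound to O1, to the new aryloxy oxygen and to C3), which loses a C3 proton, acidified by both the C2 cation and C4=O, to 2,6-lutidine and gives the 4-pyranone 9. The closest known reaction type is the Criegee rearrangement of peresters of α-alkoxy hydroperoxides (ozonolysis-derived methoxy hydroperoxides giving dialkoxycarbenium ions and then esters), together with the Hock and Dakin aryl shifts; new here are the 2-hydroperoxyflavanone substrate and the termination by β-proton loss to an aryloxy enone. No ring is closed in this step: ring C was closed in step 2 and is only raised to the pyranone level here, no stereocentre is formed, and the racemic C2 centre is destroyed. The step needs three selectivities: aryl over C3 migration (C3 is a methylene alpha to a ketone and a poor migrator, para-alkoxyphenyl is among the best), O–O over C2–OO heterolysis (trifluoroacetate is a much better leaving group than trifluoroperacetate), and proton loss over capture of 8 by water (secured by the anhydrous medium). The base is weak and hindered so that C3 is not enolised before migration, which would instead close a 2,3-epoxide.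

Step 5
Reactants: 9 5,7-bis(benzyloxy)-2-[4-(benzyloxy)phenoxy]-4H-chromen-4-one
Product: 10 5,7-dihydroxy-2-(4-hydroxyphenoxy)-4H-chromen-4-one
Conditions: H2 (1 atm), 10% Pd/C, EtOAc/MeOH, rt
Reagents that add atoms: none
Why: Hydrogenolysis of three benzyl aryl ethers under neutral conditions; the chromone C2=C3 bond and the vinylic C2–OAr bond should be untouched, as is usual for benzyl-protected flavones and chromones.

Step 6
Reactants: 10 5,7-dihydroxy-2-(4-hydroxyphenoxy)-4H-chromen-4-one; 11 1-bromo-3-methylbut-2-ene (prenyl bromide)
Product: 12 5-hydroxy-2-(4-hydroxyphenoxy)-7-[(3-methylbut-2-en-1-yl)oxy]-4H-chromen-4-one (target)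
Conditions: 11 (1.05 equiv), KHCO3 (1.5 equiv), DMF, rt to 40 °C
Reagents that add atoms: none
Why: Regioselective Williamson etherification; hydrogencarbonate should ionise only O7–H, a vinylogous acid expected to be about three pKa units more acidic than O4′–H, while O5–H is chelated to C4=O. The weak base and mild temperature should also leave the C2 aryloxy group and the new prenyl ether untouched.

## Compound list

1 | 1-(2,4,6-trihydroxyphenyl)ethanone | CC(=O)c1c(O)cc(O)cc1O | starting material
2 | 1-[2,4-bis(benzyloxy)-6-hydroxyphenyl]ethanone | CC(=O)c1c(O)cc(OCc2ccccc2)cc1OCc1ccccc1 | intermediate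
3 | 4-(benzyloxy)benzoyl chloride | O=C(Cl)c1ccc(OCc2ccccc2)cc1 | starting material
4 | 1-[2,4-bis(benzyloxy)-6-hydroxyphenyl]-3-[4-(benzyloxy)phenyl]propane-1,3-dione | O=C(CC(=O)c1ccc(OCc2ccccc2)cc1)c1c(O)cc(OCc2ccccc2)cc1OCc1ccccc1 | intermediate (not isolated)
5 | 5,7-bis(benzyloxy)-2-[4-(benzyloxy)phenyl]-2-hydroxychroman-4-one (racemic) | OC1(c2ccc(OCc3ccccc3)cc2)CC(=O)c2c(OCc3ccccc3)cc(OCc3ccccc3)cc2O1 | intermediate
6 | 5,7-bis(benzyloxy)-2-[4-(benzyloxy)phenyl]-2-hydroperoxychroman-4-one (racemic) | OOC1(c2ccc(OCc3ccccc3)cc2)CC(=O)c2c(OCc3ccccc3)cc(OCc3ccccc3)cc2O1 | intermediate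
7 | 5,7-bis(benzyloxy)-2-[4-(benzyloxy)phenyl]-4-oxochroman-2-yl peroxytrifluoroacetate (racemic) | O=C(OOC1(c2ccc(OCc3ccccc3)cc2)CC(=O)c2c(OCc3ccccc3)cc(OCc3ccccc3)cc2O1)C(F)(F)F | intermediate (not isolated)
8 | 5,7-bis(benzyloxy)-2-[4-(benzyloxy)phenoxy]-4-oxo-3,4-dihydrochromenylium trifluoroacetate | O=C1CC(Oc2ccc(OCc3ccccc3)cc2)=[O+]c2cc(OCc3ccccc3)cc(OCc3ccccc3)c21.[O-]C(=O)C(F)(F)F | intermediate (not isolated)
9 | 5,7-bis(benzyloxy)-2-[4-(benzyloxy)phenoxy]-4H-chromen-4-one | O=c1cc(Oc2ccc(OCc3ccccc3)cc2)oc2cc(OCc3ccccc3)cc(OCc3ccccc3)c12 | intermediate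
10 | 5,7-dihydroxy-2-(4-hydroxyphenoxy)-4H-chromen-4-one | O=c1cc(Oc2ccc(O)cc2)oc2cc(O)cc(O)c12 | intermediate
11 | 1-bromo-3-methylbut-2-ene | CC(C)=CCBr | starting material
12 | 5-hydroxy-2-(4-hydroxyphenoxy)-7-[(3-methylbut-2-en-1-yl)oxy]-4H-chromen-4-one | CC(C)=CCOc1cc(O)c2c(=O)cc(Oc3ccc(O)cc3)oc2c1 | target

## Step count and risk

Total step count: 6. Longest linear sequence: 6 steps (1 → 2 → 5 → 6 → 9 → 10 → 12).

**Step 4 (key step, proposed new method).** Three things may go wrong:
- The perester may ionise at the C2–OO bond instead of the O–O bond, which returns the C2 oxocarbenium ion and ends in loss of the C3 proton without oxygen insertion.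
- C3 may be deprotonated before migration, so that the enol closes onto the peroxide oxygen.
- Adventitious water may hydrolyse the dioxocarbenium ion with loss of the aryloxy group.

Fallback (known chemistry), setting out from 2 and rejoining at 9: condensation of 2 with carbon disulfide (t-BuOK, THF) should give 5,7-bis(benzyloxy)-4-hydroxy-2H-chromene-2-thione F1. S-Methylation (MeI, K2CO3, acetone) gives 5,7-bis(benzyloxy)-2-(methylsulfanyl)-4H-chromen-4-one F2, and oxidation (mCPBA, CH2Cl2) gives 5,7-bis(benzyloxy)-2-(methylsulfonyl)-4H-chromen-4-one F3, the same structure as A1. Addition–elimination with the potassium salt of 4-(benzyloxy)phenol A2 in DMF then displaces methanesulfinate and gives 9.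

**Step 3.** Acid-catalysed dehydration of the hemiketal (proton loss from the oxocarbenium ion before peroxide capture) may compete, as may peroxide attack on the open-chain diketone tautomer with carbon–carbon cleavage. Fallback, setting out from 5 and rejoining at 9, which replaces the protic exchange and the isolated hydroperoxide by an aprotic silyl peroxide sequence: 5 is silylated (Me3SiCl, imidazole) to 5,7-bis(benzyloxy)-2-[4-(benzyloxy)phenyl]-2-(trimethylsilyloxy)chroman-4-one F4. With bis(trimethylsilyl) peroxide and Me3SiOTf in CH2Cl2 at −78 °C, F4 should exchange to 5,7-bis(benzyloxy)-2-[4-(benzyloxy)phenyl]-2-(trimethylsilylperoxy)chroman-4-one F5. The same Lewis acid activates the O–O bond of F5 for the aryl shift, as in silyl-peroxide Baeyer–Villiger oxidations, and gives 9 directly.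

**Step 6.** Alkylation may be incompletely regioselective (competing reaction at O4′, double alkylation, or C-prenylation of ring A). Fallback, setting out from 10 and rejoining at 12, using orthogonal acyl protection: peracetylation (Ac2O, pyridine) gives 4-[(5,7-diacetoxy-4-oxo-4H-chromen-2-yl)oxy]phenyl acetate F6. Selective removal of the most activated 7-O-acetyl group (PhSH, imidazole, NMP) gives 4-[(5-acetoxy-7-hydroxy-4-oxo-4H-chromen-2-yl)oxy]phenyl acetate F7. Mitsunobu etherification with 3-methylbut-2-en-1-ol (PPh3, DIAD, THF) gives 4-({5-acetoxy-7-[(3-methylbut-2-en-1-yl)oxy]-4-oxo-4H-chromen-2-yl}oxy)phenyl acetate F8. Brief methanolysis (catalytic K2CO3, MeOH, 0 °C) then removes both acetates and gives 12.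

**Step 2.** Acylation may stop at the phenol oxygen, or a second aroyl group may be introduced. Fallback, setting out from 2 and rejoining at 5, the stepwise Baker–Venkataraman sequence: O-aroylation of 2 with 3 (pyridine, DMAP, CH2Cl2) gives 2-acetyl-3,5-bis(benzyloxy)phenyl 4-(benzyloxy)benzoate F9. Base-induced 1,5-acyl shift (KOH, pyridine, 50 °C) and acidic work-up then give 5 by way of 4.

## Further compounds

F1 | step 4 | 5,7-bis(benzyloxy)-4-hydroxy-2H-chromene-2-thione | S=c1cc(O)c2c(OCc3ccccc3)cc(OCc3ccccc3)cc2o1
F2 | step 4 | 5,7-bis(benzyloxy)-2-(methylsulfanyl)-4H-chromen-4-one | CSc1cc(=O)c2c(OCc3ccccc3)cc(OCc3ccccc3)cc2o1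
F3 | step 4 | 5,7-bis(benzyloxy)-2-(methylsulfonyl)-4H-chromen-4-one | CS(=O)(=O)c1cc(=O)c2c(OCc3ccccc3)cc(OCc3ccccc3)cc2o1
F4 | step 3 | 5,7-bis(benzyloxy)-2-[4-(benzyloxy)phenyl]-2-(trimethylsilyloxy)chroman-4-one | C[Si](C)(C)OC1(c2ccc(OCc3ccccc3)cc2)CC(=O)c2c(OCc3ccccc3)cc(OCc3ccccc3)cc2O1
F5 | step 3 | 5,7-bis(benzyloxy)-2-[4-(benzyloxy)phenyl]-2-(trimethylsilylperoxy)chroman-4-one | C[Si](C)(C)OOC1(c2ccc(OCc3ccccc3)cc2)CC(=O)c2c(OCc3ccccc3)cc(OCc3ccccc3)cc2O1
F6 | step 6 | 4-[(5,7-diacetoxy-4-oxo-4H-chromen-2-yl)oxy]phenyl acetate | CC(=O)Oc1ccc(Oc2cc(=O)c3c(OC(C)=O)cc(OC(C)=O)cc3o2)cc1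
F7 | step 6 | 4-[(5-acetoxy-7-hydroxy-4-oxo-4H-chromen-2-yl)oxy]phenyl acetate | CC(=O)Oc1ccc(Oc2cc(=O)c3c(OC(C)=O)cc(O)cc3o2)cc1
F8 | step 6 | 4-({5-acetoxy-7-[(3-methylbut-2-en-1-yl)oxy]-4-oxo-4H-chromen-2-yl}oxy)phenyl acetate | CC(=O)Oc1ccc(Oc2cc(=O)c3c(OC(C)=O)cc(OCC=C(C)C)cc3o2)cc1
F9 | step 2 | 2-acetyl-3,5-bis(benzyloxy)phenyl 4-(benzyloxy)benzoate | CC(=O)c1c(OC(=O)c2ccc(OCc3ccccc3)cc2)cc(OCc2ccccc2)cc1OCc1ccccc1
A1 | alternative 1 | 5,7-bis(benzyloxy)-2-(methylsulfonyl)-4H-chromen-4-one | CS(=O)(=O)c1cc(=O)c2c(OCc3ccccc3)cc(OCc3ccccc3)cc2o1
A2 | alternative 1 | 4-(benzyloxy)phenol | Oc1ccc(OCc2ccccc2)cc1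
A3 | alternative 2 | 1-(benzyloxy)-4-(ethynyloxy)benzene | C#COc1ccc(OCc2ccccc2)cc1
A4 | alternative 2 | 3,5-bis(benzyloxy)-2-iodophenol | Oc1cc(OCc2ccccc2)cc(OCc2ccccc2)c1I
A5 | alternative 2 | 1-[2,4-bis(benzyloxy)-6-hydroxyphenyl]-3-[4-(benzyloxy)phenoxy]prop-2-yn-1-one | O=C(C#COc1ccc(OCc2ccccc2)cc1)c1c(O)cc(OCc2ccccc2)cc1OCc1ccccc1
A6 | alternative 3 | 5,7-bis(benzyloxy)-4-hydroxy-2H-chromen-2-one | O=c1cc(O)c2c(OCc3ccccc3)cc(OCc3ccccc3)cc2o1
A7 | alternative 3 | bis[4-(benzyloxy)phenyl]iodonium trifluoromethanesulfonate | [O-]S(=O)(=O)C(F)(F)F.c1ccc(COc2ccc([I+]c3ccc(OCc4ccccc4)cc3)cc2)cc1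
A8 | alternative 3 | 5,7-bis(benzyloxy)-4-[4-(benzyloxy)phenoxy]-2H-chromen-2-one | O=c1cc(Oc2ccc(OCc3ccccc3)cc2)c2c(OCc3ccccc3)cc(OCc3ccccc3)cc2o1
A9 | alternative 3 | 5,7-bis(benzyloxy)-3-[4-(benzyloxy)phenyl]-4-hydroxy-2H-chromen-2-one | O=c1oc2cc(OCc3ccccc3)cc(OCc3ccccc3)c2c(O)c1-c1ccc(OCc2ccccc2)cc1
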